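(The readings stem from a simulated flask with made-up constants; scatter was added.)

We start with an easy step: for the flask we multiply the charge of reagent in the second phase by the time and get 73.4 M·s. This exposure, reagent charge times time, is the variable of our rule of thumb. While reagent stays steady (the pseudo-first-order picture), and at a fixed ratio of phase volumes, the fraction of substrate turned into target should follow exposure.

| flask | substrate | reagent in the second phase | remark | time | volume of the second phase over the first |
|---|---|---|---|---|---|
| north-west | 0.051 M | 0.086 M | run made earlier |  |  |
| north | 0.051 M | 0.13 M | run made earlier |  |  |
| west | 0.10 M | 0.0612 M | run made earlier |  |  |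
| flask | 0.051 M | 0.0612 M |  | 20 min | 1.0 |

| run | time / min | target / % |
|---|---|---|
| north-west | 2.00 | 3.0 |
| north-west | 4.00 | 7.3 |
| north-west | 6.00 | 10.7 |
| north-west | 8.00 | 13.4 |
| north-west | 10.0 | 16.2 |
| north-west | 12.0 | 19.7 |
| north | 0.833 | 1.5 |
| north | 2.50 | 5.9 |
| north | 4.00 | 11.2 |
| north | 6.00 | 15.9 |
| north | 10.0 | 24.3 |
| north | 12.0 | 26.8 |
| west | 1.00 | 1.2 |
| west | 3.00 | 3.3 |
| west | 6.00 | 6.7 |
| west | 8.00 | 9.8 |
| west | 12.0 | 13.9 |

(each reading ± 0.5 percentage points)

- in the second phase: reagent in the second phase; everything else is in the first
- charges count per volume of the first phase; a concentration in a rate is the amount of a species over the volume of its own phase; every rate counts per litre of the first phase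
- the earlier runs hold the two phases in the same ratio of volumes as the flask asked about

* the target standing at 20 min, as a percentage of the substrate charged
* the change that raises the amount of target at 20 min, in percent of the substrate charged most ("none" if none brings more than 2 percentage points) (red / ochre / none)
* amount of target at 20 min, in percent of the substrate charged, after ochre

- red: doubling the amount of reagent in the second phase, all else as stated
- ochre: doubling the transfer coefficient of the reagent in the second phase, all else as stated

We work in powers of ten. At their last readings, the north-west and north runs share a time, and their log yield ratio over their log exposure ratio gives a slope, read with the scatter of those readings, of 0.745. The flask stands 0.0741 powers of ten above the north-west exposure, so the rule gives 22.4%.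

The border we watch is the fraction of the reagent charge turned into target, yield times substrate charge over reagent charge. At the last readings that is 11.7% in the north-west run but 22.7% in the west run. In the west run, whose substrate charge also differs, the rule's 15.3% overshoots the reading of 13.9%. At the rule's figure the flask stands at 18.6%, between the two, so we commit to a little under the rule. Red doubles exposure, for a rule gain of 15 percentage points; ochre leaves exposure unchanged.

The forecast says 21% for the flask, red as the best change and 21.6% after ochre, holding that ochre “only shortens the lag and trims a small resistance”.

The flask gives 21.4%, 1.00 point under the rule. Red is best, gaining 12 points; ochre gains 0.35 points, reaching 21.8%.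

    reagent in the reaction phase ⇌ reagent in the second phase, rate k1*([reagent in the reaction phase] - [reagent in the second phase]/K1) per volume of the first phase (partition coefficient = 0.640, kL = 0.00720 s⁻¹)
    substrate + reagent in the reaction phase → target (k = 0.00790 L mol⁻¹ s⁻¹)
    reagent in the reaction phase + target → over-reacted product (k = 0.00590 L mol⁻¹ s⁻¹)
    target ⇌ isomer of the product (K = 2.20, k = 1.00 × 10⁻⁴ s⁻¹)

Half the target-forming turnover was done by 9.13 min, with reagent in the reaction phase at 0.0325 M at 10.0 min. Over-reaction came late: 3.9% of its turnover stood at 4.00 min, yet target was still made 2.95 times faster than used up at the end. For the forecast's 21% to be wrong, a run would have to show another charge of reagent in the second phase: the computed answer has moved 5 points at 0.0436 M below and 0.0824 M above, with the other amounts and the time held.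

Read at 12 min, the same flask has exposure 44.1 M·s, so the rule gives 15.3%, with 12.7% of the reagent charge turned into target. The computed flask gives 14.9%.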